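**Retrosynthetic overview**
1. Target 37 ⇐ desilylation and bis-angeloylation of the 7-O-silyl triol 34 ⇐ hydroxyl-directed reduction of the C7 ketone of keto-diol 28.
2. C3 methyl ⇐ cuprate addition to enone 25 ⇐ IBX dehydrogenation and ozonolysis of the exocyclic methylene of 22 (gives the C1 ketone).
3. Seven-membered ring ⇐ intramolecular reductive aldol (C6 to C5) of the enone-cyclobutanone 18, then radical removal of the C5 hydroxyl.
4. Cyclobutane and six-membered ring together (bicyclo[3.1.1]heptanone 18) ⇐ intramolecular [2+2] cycloaddition of vinylketene 17 made from trienoic acid 15; the dioxolane decides the alkene face.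
5. 15 ⇐ D-erythrose acetonide 1 (source of C8 and C9) by alkyne homologation, carboalumination/conjugate addition and HWE. Ring order: four- and six-membered rings in one step, then the seven-membered ring.

Assumption: tricyclic compounds carry longipinane numbering (C1 ketone, C2, C3 CHMe, C4 and C11 bridgeheads, C5 cyclobutane CH, C6 CMe2, C7–C9 oxygenated carbons, C10 quaternary C–Me); 1 and 35 are taken as purchasable.

**Route**

Step 1
Reactants: 1 2,3-O-isopropylidene-D-erythrose (lactol); 2 dimethyl (1-diazo-2-oxopropyl)phosphonate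
Product: 3 [(4R,5S)-5-ethynyl-2,2-dimethyl-1,3-dioxolan-4-yl]methanol
Conditions: K2CO3, MeOH, 0 °C → rt
Reagents that add atoms: dimethyl (1-diazo-2-oxopropyl)phosphonate, COP(=O)(OC)C(=[N+]=[N-])C(C)=O
Why: Seyferth–Gilbert homologation with the Ohira–Bestmann reagent turns the open-chain aldehyde tautomer of the lactol into the terminal alkyne under mild base, so both stereocentres (future C8 and C9) are carried over unchanged from D-erythrose.

Step 2
Reactants: 3 alkynol; 4 trimethylaluminium; 5 but-3-en-2-one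
Product: 7 (5E)-6-[(4S,5R)-5-(hydroxymethyl)-2,2-dimethyl-1,3-dioxolan-4-yl]hept-5-en-2-one, via alkenylalane 6 (not isolated)
Conditions: Me3Al (3 equiv), Cp2ZrCl2 (0.2 equiv), CH2Cl2, 0 °C → rt; then THF, CuBr·SMe2 (10 mol %), 5, −20 → 0 °C; Rochelle salt work-up
Reagents that add atoms: trimethylaluminium, C[Al](C)C; but-3-en-2-one, CC(=O)C=C
Why: Negishi Zr-catalysed carboalumination adds Me and Al syn across the alkyne (Me to the internal carbon) and the alkenylalane is transferred with retention in a Cu-catalysed conjugate addition, which fixes the E trisubstituted alkene (chain cis to methyl); no stereocentre is formed.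

Step 3
Reactants: 7 hydroxy ketone; 8 trimethyl phosphonoacetate
Product: 9 methyl (2E,6E)-7-[(4S,5R)-5-(hydroxymethyl)-2,2-dimethyl-1,3-dioxolan-4-yl]-3-methylocta-2,6-dienoate
Conditions: NaH (2.2 equiv), THF, 0 → 50 °C; minor 2Z isomer removed by chromatography
Reagents that add atoms: trimethyl phosphonoacetate, COC(=O)CP(=O)(OC)OC
Why: Horner–Wadsworth–Emmons olefination of the methyl ketone gives mainly the 2E enoate, in which the C3 methyl is cis to the ester as needed for γ-deprotonation in step 8.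

Step 4
Reactants: 9 hydroxy ester
Product: 10 methyl (2E,6E)-7-[(4S,5S)-5-formyl-2,2-dimethyl-1,3-dioxolan-4-yl]-3-methylocta-2,6-dienoate
Conditions: Dess–Martin periodinane, NaHCO3, CH2Cl2, 0 °C → rt
Reagents that add atoms: none
Why: Dess–Martin oxidation under buffered, non-basic conditions gives the α-alkoxy aldehyde without epimerising the cis-dioxolane.

Step 5
Reactants: 10 aldehyde ester; 11 isopropenylmagnesium bromide
Product: 12 methyl (2E,6E)-7-[(4S,5R)-5-(1-hydroxy-2-methylprop-2-en-1-yl)-2,2-dimethyl-1,3-dioxolan-4-yl]-3-methylocta-2,6-dienoate (both carbinol epimers)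
Conditions: THF, −78 °C; aq. NH4Cl
Reagents that add atoms: isopropenylmagnesium bromide, CC(=C)[Mg]Br
Why: Grignard 1,2-addition is much faster at the aldehyde than at the hindered β,β-disubstituted enoate at −78 °C; the new carbinol centre is uncontrolled but is erased in step 7.

Step 6
Reactants: 12 allylic alcohol ester; 13 lithium hydroxide
Product: 14 (2E,6E)-7-[(4S,5R)-5-(1-hydroxy-2-methylprop-2-en-1-yl)-2,2-dimethyl-1,3-dioxolan-4-yl]-3-methylocta-2,6-dienoic acid (both carbinol epimers)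
Conditions: LiOH, THF/MeOH/H2O, 40 °C; then 1 M HCl to pH 4
Reagents that add atoms: lithium hydroxide, [Li+].[OH-]
Why: plain saponification of the enoate, done at this stage because no base-labile stereocentre is present yet.

Step 7
Reactants: 14 allylic alcohol acid
Product: 15 (2E,6E)-7-[(4S,5S)-2,2-dimethyl-5-(2-methylprop-2-enoyl)-1,3-dioxolan-4-yl]-3-methylocta-2,6-dienoic acid
Conditions: Dess–Martin periodinane, NaHCO3, CH2Cl2, 0 °C → rt
Reagents that add atoms: none
Why: Dess–Martin oxidation of the allylic alcohol gives the isopropenyl ketone, the precursor of a regiodefined enolate, and removes the undefined centre.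

Step 8
Reactants: 15 trienoic acid
Product: 18 (1S,5R,7R)-7-[(4S,5S)-2,2-dimethyl-5-(2-methylprop-2-enoyl)-1,3-dioxolan-4-yl]-7-methyl-2-methylidenebicyclo[3.1.1]heptan-6-one, via acid chloride 16 (not isolated), via vinylketene 17 (not isolated)
Conditions: 1-chloro-N,N,2-trimethylprop-1-en-1-amine, CH2Cl2, 0 °C; then syringe-pump addition to Et3N (3 equiv), BHT (cat.), PhMe, 110 °C, 5 mM
Reagents that add atoms: none
Why: dehydrochlorination at the cis γ-methyl gives the vinylketene, whose intramolecular thermal ketene–alkene [2+2] cycloaddition (Snider type) bonds the ketene carbonyl carbon to the CH terminus and the α-carbon to the disubstituted terminus, forming cyclobutanone and six-membered ring together; the E-alkene is transferred suprafacially (methyl syn to the three-carbon bridge) and the ketene should attack the face anti to the acyl-bearing dioxolane carbon with the allylic C–O inside (a model prediction without direct precedent for ketenes), which sets C4, C10 and C11 from the bought stereocentres.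

Step 9
Reactants: 18 enone-cyclobutanone
Product: 19 tricyclic β-hydroxy ketone (5-hydroxy-8,9-O-isopropylidene-1-methylidene-3-demethyllongipinan-7-one)
Conditions: [(Ph3P)CuH]6 (0.35 equiv), PhMe/THF, −40 → 0 °C; aq. NH4Cl
Reagents that add atoms: none
Why: Stryker conjugate reduction makes the tetrasubstituted copper enolate regiospecifically and its intramolecular aldol addition to the strained, non-enolisable cyclobutanone (reductive aldol cyclisation) closes the seven-membered ring and creates the C6 gem-dimethyl carbon; the tether reaches the carbonyl only from the face opposite the three-carbon bridge, which fixes C5.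

Step 10
Reactants: 19 tertiary alcohol; 20 methyl chlorooxoacetate
Product: 21 5-O-(methoxyoxalyl) ester of 19
Conditions: pyridine, DMAP (cat.), CH2Cl2, 0 °C → rt
Reagents that add atoms: methyl chlorooxoacetate, COC(=O)C(Cl)=O
Why: DMAP-catalysed acylation turns the hindered tertiary alcohol into a methyl oxalate, the radical leaving group, under conditions too mild for retro-aldol cleavage.

Step 11
Reactants: 21 oxalate
Product: 22 8,9-O-isopropylidene-1-methylidene-3-demethyllongipinan-7-one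
Conditions: Bu3SnH, AIBN (cat.), PhMe, 100 °C
Reagents that add atoms: none
Why: tin hydride radical deoxygenation of the tertiary oxalate (Barton–McCombie type, oxalate variant) gives a cyclobutyl radical that cannot eliminate and takes up hydrogen on the only face left open by the ring tether, so C5–H is syn to the three-carbon bridge as in the target.

Step 12
Reactants: 22 methylidene ketone; 23 ozone
Product: 24 8,9-O-isopropylidene-3-demethyllongipinane-1,7-dione
Conditions: O3, CH2Cl2/MeOH, −78 °C; then Me2S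
Reagents that add atoms: ozone, [O-][O+]=O
Why: ozonolysis with reductive work-up cleaves the only C=C bond, the exocyclic methylene, to the C1 ketone.

Step 13
Reactants: 24 diketone
Product: 25 8,9-O-isopropylidene-3-demethyllongipin-2-ene-1,7-dione
Conditions: IBX (2.5 equiv), DMSO/PhF, 70 °C
Reagents that add atoms: none
Why: IBX dehydrogenation can desaturate only C2–C3 (C11 is a bridgehead and the C7 ketone is flanked by a quaternary carbon and the dioxolane), giving the apoverbenone-type enone.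

Step 14
Reactants: 25 enone; 26 methyllithium
Product: 27 8,9-O-isopropylidene-8,9-dihydroxylongipinane-1,7-dione (3R)
Conditions: Me2CuLi (from 26 and CuI), Et2O, −78 → −20 °C; aq. NH4Cl
Reagents that add atoms: methyllithium (as lithium dimethylcuprate), C[Li]
Why: Gilman cuprate conjugate addition occurs on the enone face turned to the C5–H bridge, away from the C10 methyl over the other face, which sets the C3 methyl centre as in the target; the hindered C7 ketone is not attacked.

Step 15
Reactants: 27 acetonide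
Product: 28 8,9-dihydroxylongipinane-1,7-dione
Conditions: TFA/H2O 9:1, CH2Cl2, 0 °C
Reagents that add atoms: none
Why: acid hydrolysis of the isopropylidene acetal frees the cis-8,9-diol without touching a stereocentre.

Step 16
Reactants: 28 keto-diol
Product: 29 (3R,4S,5S,7S,8R,9S,10R,11R)-7,8,9-trihydroxylongipinan-1-one
Conditions: Me4NBH(OAc)3, MeCN/AcOH 1:1, −25 °C
Reagents that add atoms: none
Why: Evans–Saksena hydroxyl-directed reduction: the borohydride is bound by the C8 and C9 hydroxyls and delivers hydride to their face of the C7 carbonyl, giving the 7-hydroxyl anti to both, while the C1 ketone has no neighbouring hydroxyl and is left alone.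

Step 17
Reactants: 29 triol; 30 phenylboronic acid; 31 tert-butyldimethylsilyl trifluoromethanesulfonate
Product: 34 7-O-(tert-butyldimethylsilyl)-7,8,9-trihydroxylongipinan-1-one, via cyclic phenylboronate 32 (not isolated), via silylated phenylboronate 33 (not isolated)
Conditions: 30, MgSO4, CH2Cl2, rt; 2,6-lutidine, 31, −40 → 0 °C; then pinacol, MeOH, rt
Reagents that add atoms: tert-butyldimethylsilyl trifluoromethanesulfonate, CC(C)(C)[Si](C)(C)OS(=O)(=O)C(F)(F)F
Why: the cis-8,9-diol is masked in situ as a cyclic phenylboronate (the trans-7,8 pair cannot form one), so silylation takes the C7 hydroxyl and boronate exchange with pinacol returns the diol; no stereocentre changes.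

Step 18
Reactants: 34 silyl ether diol; 35 angelic anhydride
Product: 36 7-O-(tert-butyldimethylsilyl)-8,9-di-O-angeloyl-7,8,9-trihydroxylongipinan-1-one
Conditions: LiHMDS (2.1 equiv), THF, −78 °C; 35 (3 equiv), −78 → 0 °C; aq. NH4Cl
Reagents that add atoms: angelic anhydride, C/C=C(/C)C(=O)OC(=O)/C(C)=C\C
Why: acylation of the two lithium alkoxides with the anhydride uses no nucleophilic amine catalyst, which keeps the Z (angelate) geometry, and with C7 silylated only O8 and O9 can react.

Step 19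
Reactants: 36 silyl ether diester
Product: 37 target
Conditions: HF·pyridine, THF/pyridine, 0 °C → rt
Reagents that add atoms: none
Why: fluoride cleavage of the silyl ether under buffered acidic conditions releases the C7 hydroxyl without acyl migration or Z/E isomerisation of the angelates.

**Compound list**
1 | 2,3-O-isopropylidene-D-erythrose, lactol form, (3aR,6aR)-2,2-dimethyltetrahydrofuro[3,4-d][1,3]dioxol-4-ol, anomer mixture | OC1OC[C@H]2OC(C)(C)O[C@@H]12 | starting material
2 | dimethyl (1-diazo-2-oxopropyl)phosphonate (Ohira–Bestmann reagent) | COP(=O)(OC)C(=[N+]=[N-])C(C)=O | starting material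
3 | [(4R,5S)-5-ethynyl-2,2-dimethyl-1,3-dioxolan-4-yl]methanol | C#C[C@@H]1OC(C)(C)O[C@@H]1CO | intermediate
4 | trimethylaluminium | C[Al](C)C | starting material
5 | but-3-en-2-one | CC(=O)C=C | starting material
6 | (E)-alkenyl(dimethyl)alane from syn-methylalumination of 3, as its O-dimethylaluminium alkoxide | C[Al](C)/C=C(\C)[C@@H]1OC(C)(C)O[C@@H]1CO[Al](C)C | intermediate
7 | (5E)-6-[(4S,5R)-5-(hydroxymethyl)-2,2-dimethyl-1,3-dioxolan-4-yl]hept-5-en-2-one | CC(=O)CC/C=C(\C)[C@@H]1OC(C)(C)O[C@@H]1CO | intermediate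
8 | trimethyl phosphonoacetate | COC(=O)CP(=O)(OC)OC | starting material
9 | methyl (2E,6E)-7-[(4S,5R)-5-(hydroxymethyl)-2,2-dimethyl-1,3-dioxolan-4-yl]-3-methylocta-2,6-dienoate | COC(=O)/C=C(\C)CC/C=C(\C)[C@@H]1OC(C)(C)O[C@@H]1CO | intermediate
10 | methyl (2E,6E)-7-[(4S,5S)-5-formyl-2,2-dimethyl-1,3-dioxolan-4-yl]-3-methylocta-2,6-dienoate | COC(=O)/C=C(\C)CC/C=C(\C)[C@@H]1OC(C)(C)O[C@@H]1C=O | intermediate
11 | isopropenylmagnesium bromide | CC(=C)[Mg]Br | starting material
12 | methyl (2E,6E)-7-[(4S,5R)-5-(1-hydroxy-2-methylprop-2-en-1-yl)-2,2-dimethyl-1,3-dioxolan-4-yl]-3-methylocta-2,6-dienoate, both carbinol epimers | COC(=O)/C=C(\C)CC/C=C(\C)[C@@H]1OC(C)(C)O[C@@H]1C(O)C(C)=C | intermediate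
13 | lithium hydroxide | [Li+].[OH-] | starting material
14 | (2E,6E)-7-[(4S,5R)-5-(1-hydroxy-2-methylprop-2-en-1-yl)-2,2-dimethyl-1,3-dioxolan-4-yl]-3-methylocta-2,6-dienoic acid, both carbinol epimers | OC(=O)/C=C(\C)CC/C=C(\C)[C@@H]1OC(C)(C)O[C@@H]1C(O)C(C)=C | intermediate
15 | (2E,6E)-7-[(4S,5S)-2,2-dimethyl-5-(2-methylprop-2-enoyl)-1,3-dioxolan-4-yl]-3-methylocta-2,6-dienoic acid | OC(=O)/C=C(\C)CC/C=C(\C)[C@@H]1OC(C)(C)O[C@@H]1C(=O)C(C)=C | intermediate
16 | (2E,6E)-7-[(4S,5S)-2,2-dimethyl-5-(2-methylprop-2-enoyl)-1,3-dioxolan-4-yl]-3-methylocta-2,6-dienoyl chloride | ClC(=O)/C=C(\C)CC/C=C(\C)[C@@H]1OC(C)(C)O[C@@H]1C(=O)C(C)=C | intermediate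
17 | (6E)-7-[(4S,5S)-2,2-dimethyl-5-(2-methylprop-2-enoyl)-1,3-dioxolan-4-yl]-3-methylideneocta-1,6-dien-1-one (vinylketene) | O=C=CC(=C)CC/C=C(\C)[C@@H]1OC(C)(C)O[C@@H]1C(=O)C(C)=C | intermediate
18 | (1S,5R,7R)-7-[(4S,5S)-2,2-dimethyl-5-(2-methylprop-2-enoyl)-1,3-dioxolan-4-yl]-7-methyl-2-methylidenebicyclo[3.1.1]heptan-6-one | O=C1[C@@H]2CCC(=C)[C@H]1[C@]2(C)[C@@H]3OC(C)(C)O[C@@H]3C(=O)C(C)=C | intermediate
19 | 5-hydroxy-8,9-O-isopropylidene-8,9-dihydroxy-1-methylidene-3-demethyllongipinan-7-one; C4, C8, C9, C10, C11 as in 37, C5–OH on the side of the C1–C3 bridge | CC1(C)O[C@@H]2C(=O)C(C)(C)[C@@]3(O)[C@@H]4CCC(=C)[C@H]3[C@]4(C)[C@@H]2O1 | intermediate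
20 | methyl chlorooxoacetate | COC(=O)C(Cl)=O | starting material
21 | 5-O-(methoxyoxalyl) ester of 19 | CC1(C)O[C@@H]2C(=O)C(C)(C)[C@@]3(OC(=O)C(=O)OC)[C@@H]4CCC(=C)[C@H]3[C@]4(C)[C@@H]2O1 | intermediate
22 | 8,9-O-isopropylidene-8,9-dihydroxy-1-methylidene-3-demethyllongipinan-7-one; C4, C5, C8, C9, C10, C11 as in 37 | CC1(C)O[C@@H]2C(=O)C(C)(C)[C@H]3[C@@H]4CCC(=C)[C@H]3[C@]4(C)[C@@H]2O1 | intermediate
23 | ozone | [O-][O+]=O | starting material
24 | 8,9-O-isopropylidene-8,9-dihydroxy-3-demethyllongipinane-1,7-dione | CC1(C)O[C@@H]2C(=O)C(C)(C)[C@H]3[C@@H]4CCC(=O)[C@H]3[C@]4(C)[C@@H]2O1 | intermediate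
25 | 8,9-O-isopropylidene-8,9-dihydroxy-3-demethyllongipin-2-ene-1,7-dione | CC1(C)O[C@@H]2C(=O)C(C)(C)[C@H]3[C@@H]4C=CC(=O)[C@H]3[C@]4(C)[C@@H]2O1 | intermediate
26 | methyllithium | C[Li] | starting material
27 | 8,9-O-isopropylidene-8,9-dihydroxylongipinane-1,7-dione; C3 (R), C4, C5, C8, C9, C10, C11 as in 37 | CC1(C)O[C@@H]2C(=O)C(C)(C)[C@H]3[C@@H]4[C@H](C)CC(=O)[C@H]3[C@]4(C)[C@@H]2O1 | intermediate
28 | 8,9-dihydroxylongipinane-1,7-dione; all centres as in 37 | O[C@@H]1C(=O)C(C)(C)[C@H]2[C@@H]3[C@H](C)CC(=O)[C@H]2[C@]3(C)[C@@H]1O | intermediate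
29 | (3R,4S,5S,7S,8R,9S,10R,11R)-7,8,9-trihydroxylongipinan-1-one | O[C@@H]1[C@@H](O)C(C)(C)[C@H]2[C@@H]3[C@H](C)CC(=O)[C@H]2[C@]3(C)[C@@H]1O | intermediate
30 | phenylboronic acid | OB(O)c1ccccc1 | starting material
31 | tert-butyldimethylsilyl trifluoromethanesulfonate | CC(C)(C)[Si](C)(C)OS(=O)(=O)C(F)(F)F | starting material
32 | 8,9-O-(phenylboranediyl) derivative of 29 (cyclic phenylboronate) | c1ccccc1B2O[C@@H]3[C@@H](O)C(C)(C)[C@H]4[C@@H]5[C@H](C)CC(=O)[C@H]4[C@]5(C)[C@@H]3O2 | intermediate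
33 | 7-O-(tert-butyldimethylsilyl) derivative of 32 | c1ccccc1B2O[C@@H]3[C@@H](O[Si](C)(C)C(C)(C)C)C(C)(C)[C@H]4[C@@H]5[C@H](C)CC(=O)[C@H]4[C@]5(C)[C@@H]3O2 | intermediate
34 | 7-O-(tert-butyldimethylsilyl)-7,8,9-trihydroxylongipinan-1-one, 8,9-diol free; all centres as in 37 | O[C@@H]1[C@@H](O[Si](C)(C)C(C)(C)C)C(C)(C)[C@H]2[C@@H]3[C@H](C)CC(=O)[C@H]2[C@]3(C)[C@@H]1O | intermediate
35 | (2Z)-2-methylbut-2-enoic anhydride (angelic anhydride) | C/C=C(/C)C(=O)OC(=O)/C(C)=C\C | starting material
36 | 7-O-(tert-butyldimethylsilyl)-1-oxolongipinane-8,9-diyl bis[(2Z)-2-methylbut-2-enoate]; all centres as in 37 | C/C=C(/C)C(=O)O[C@@H]1[C@@H](O[Si](C)(C)C(C)(C)C)C(C)(C)[C@H]2[C@@H]3[C@H](C)CC(=O)[C@H]2[C@]3(C)[C@@H]1OC(=O)/C(C)=C\C | intermediate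
37 | (3R,4S,5S,7S,8R,9S,10R,11R)-7-hydroxy-1-oxolongipinane-8,9-diyl bis[(2Z)-2-methylbut-2-enoate], i.e. (1R,2R,3S,4R,5S,7S,8S,9R)-5-hydroxy-2,6,6,9-tetramethyl-11-oxotricyclo[5.4.0.0^2,8]undecane-3,4-diyl bis[(2Z)-2-methylbut-2-enoate] | C/C=C(/C)C(=O)O[C@@H]1[C@@H](O)C(C)(C)[C@H]2[C@@H]3[C@H](C)CC(=O)[C@H]2[C@]3(C)[C@@H]1OC(=O)/C(C)=C\C | target

**Count and risks**
Total steps: 19. Longest linear sequence: 19 (the route is linear from 1; every other input is a purchased reagent).

Most likely to fail, with fallbacks: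

Step 8 (ketene [2+2]). The alkene carries an allylic oxygen, so it may be sluggish; the face selectivity rests on a model; and the α-alkoxy enone may epimerise or polymerise in hot amine. The fallback sets out from 12 and returns at 18. The carbinol of 12 is silylated (TBSCl, imidazole) to the silyl ether ester F1. Saponification gives the silyl ether acid F2. This is taken through its acid chloride F3 and the vinylketene F4 to the silyl ether cycloadduct F5, so that neither an enolisable α-alkoxy ketone nor a free enone meets the base. TBAF then gives the cycloadduct alcohol F6, and Dess–Martin oxidation gives 18.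

Step 9 (reductive aldol to the seven-membered ring). The tetrasubstituted enolate must attack a hindered cyclobutanone, and the aldolate can revert. The fallback sets out from 18 and returns at 19. Rh-catalysed 1,4-hydrosilylation (Et3SiH, (Ph3P)3RhCl) gives the triethylsilyl enol ether F7. This is closed by an intramolecular Mukaiyama aldol addition (BF3·OEt2, CH2Cl2, −78 °C) under acidic rather than basic control, giving 19 after work-up.

Step 18 (bis-angeloylation). Two hindered secondary alkoxides must be acylated without Z to E drift, next to an enolisable ketone. The fallback sets out from 34 and returns at 36. Both hydroxyls are esterified with 2-[bis(2,2,2-trifluoroethoxy)phosphoryl]propanoic acid (DCC, DMAP) to the bis(phosphonopropanoate) F8. The two Z-trisubstituted enoates are then built on the molecule by Still–Gennari olefination with acetaldehyde (KHMDS, 18-crown-6, THF, −78 °C), giving 36.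

**Further compounds**
F1 | step 8 | methyl (2E,6E)-7-[(4S,5S)-5-{1-[tert-butyl(dimethyl)silyl]oxy-2-methylprop-2-en-1-yl}-2,2-dimethyl-1,3-dioxolan-4-yl]-3-methylocta-2,6-dienoate (carbinol epimers) | COC(=O)/C=C(\C)CC/C=C(\C)[C@@H]1OC(C)(C)O[C@@H]1C(O[Si](C)(C)C(C)(C)C)C(C)=C
F2 | step 8 | (2E,6E)-7-[(4S,5S)-5-{1-[tert-butyl(dimethyl)silyl]oxy-2-methylprop-2-en-1-yl}-2,2-dimethyl-1,3-dioxolan-4-yl]-3-methylocta-2,6-dienoic acid | OC(=O)/C=C(\C)CC/C=C(\C)[C@@H]1OC(C)(C)O[C@@H]1C(O[Si](C)(C)C(C)(C)C)C(C)=C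
F3 | step 8 | acid chloride of F2 | ClC(=O)/C=C(\C)CC/C=C(\C)[C@@H]1OC(C)(C)O[C@@H]1C(O[Si](C)(C)C(C)(C)C)C(C)=C
F4 | step 8 | vinylketene from F3, (6E)-7-[silyloxyalkyl-dioxolanyl]-3-methylideneocta-1,6-dien-1-one | O=C=CC(=C)CC/C=C(\C)[C@@H]1OC(C)(C)O[C@@H]1C(O[Si](C)(C)C(C)(C)C)C(C)=C
F5 | step 8 | (1S,5R,7R)-7-[(4S,5S)-5-{1-[tert-butyl(dimethyl)silyl]oxy-2-methylprop-2-en-1-yl}-2,2-dimethyl-1,3-dioxolan-4-yl]-7-methyl-2-methylidenebicyclo[3.1.1]heptan-6-one | O=C1[C@@H]2CCC(=C)[C@H]1[C@]2(C)[C@@H]3OC(C)(C)O[C@@H]3C(O[Si](C)(C)C(C)(C)C)C(C)=C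
F6 | step 8 | (1S,5R,7R)-7-[(4S,5R)-5-(1-hydroxy-2-methylprop-2-en-1-yl)-2,2-dimethyl-1,3-dioxolan-4-yl]-7-methyl-2-methylidenebicyclo[3.1.1]heptan-6-one | O=C1[C@@H]2CCC(=C)[C@H]1[C@]2(C)[C@@H]3OC(C)(C)O[C@@H]3C(O)C(C)=C
F7 | step 9 | triethylsilyl enol ether of 18, (1S,5R,7R)-7-{(4S,5S)-2,2-dimethyl-5-[2-methyl-1-(triethylsilyloxy)prop-1-en-1-yl]-1,3-dioxolan-4-yl}-7-methyl-2-methylidenebicyclo[3.1.1]heptan-6-one | O=C1[C@@H]2CCC(=C)[C@H]1[C@]2(C)[C@@H]3OC(C)(C)O[C@@H]3C(O[Si](CC)(CC)CC)=C(C)C
F8 | step 18 | 7-O-(tert-butyldimethylsilyl)-1-oxolongipinane-8,9-diyl bis{2-[bis(2,2,2-trifluoroethoxy)phosphoryl]propanoate} | CC(P(=O)(OCC(F)(F)F)OCC(F)(F)F)C(=O)O[C@@H]1[C@@H](O[Si](C)(C)C(C)(C)C)C(C)(C)[C@H]2[C@@H]3[C@H](C)CC(=O)[C@H]2[C@]3(C)[C@@H]1OC(=O)C(C)P(=O)(OCC(F)(F)F)OCC(F)(F)F
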